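The leftover in Tuesday's run at 20.0 h, what the readings of L and D leave of the Q charged, is 10.0 %, and I count it as Q.

| flask | Q | remark | time |
|---|---|---|---|
| Tuesday's | 0.050 M | run made earlier |  |
| Friday's | 0.025 M | run made earlier |  |
| Thursday's | 0.10 M | run made earlier |  |
| dusk | 0.050 M | one stirred flow tank at steady state, fed with the mixture as stated, mean residence time 60.0 h |  |
| noon | 0.050 M | one stirred flow tank at steady state, fed with the mixture as stated, mean residence time 20 h |  |
| summer | 0.050 M | a closed flask charged with all of it at once and left for 20 h | 20 h |

- Tuesday's (time / h: L / %, D / %): 5.00: 39, 5; 10.0: 52, 12; 15.0: 58, 23; 20.0: 57, 33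
- Friday's (time / h: L / %, D / %): 4.00: 34, 2; 8.00: 48, 9; 12.0: 59, 20; 15.0: 60, 26
- Thursday's (time / h: L / %, D / %): 1.33: 17, 0; 3.00: 27, 4; 6.00: 43, 9; 15.0: 56, 22

(standard deviation of a reading: 2 percentage points)

- the set-up with the highest amount of L at the outlet or at the end, in percent of the Q put in ("none" if the first two lie within 2 percentage points) (dusk / noon / summer / none)
- amount of L at the outlet or at the end, in percent of the Q put in, dusk
- amount of L at the outlet or at the end, in percent of the Q put in, noon
- amount of L at the outlet or at the end, in percent of the Q put in, summer

- the stated concentrations are those of everything mixed, before any reaction; amounts are the same in each set-up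
- the earlier runs were made in a closed, stirred flask

At 15.0 h, L reads 60 %, 58 % and 56 % for charges of 0.025 M, 0.050 M and 0.10 M. That spread is close to the scatter, so I take the steps as first order. Tuesday's leftover then gives n = 2.30 turnovers, n being rate constant times time (in a tank, the Damköhler number).

Noon looks nearly the same as Tuesday's run, with the same charge and a residence time equal to that reading time, so it has the same n. The two still end apart:

closed flask: c_Q / charge = exp(−n)

stirred tank: c_Q / charge = 1 / (1 + n)

Tuesday's flask starts at the full charge, whereas the noon tank reacts throughout at its outlet c_Q, 30.3 % of the charge, which is lower. So I count more leftover at noon than in Tuesday's flask. Dusk has n scaled by its longer residence time, and I count 12.6 % left there.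

For the next step, D gains per hour about 0.0362 h⁻¹ of L in Tuesday's run. In a tank, c_D/c_L then equals the turnovers of L, 0.724 at noon and 2.17 at dusk, though Tuesday's last reading stands at 0.579. I reckon L at 40.4 % for noon and 27.6 % for dusk. Summer repeats Tuesday's recipe, so it should read 57 %, more L than I reckon for either tank.

The forecast gives 27.6 %, 40.5 % and 57 % for dusk, noon and summer, and concludes: “The closed flask is best.”

The flask gives L of 47.1 % at dusk, 45.2 % at noon and 56.9 % in summer, so summer is best.

    Q ⇌ Z (K = 0.360, k = 8.30 × 10⁻⁴ s⁻¹)
    Q → L (k = 4.40 × 10⁻⁵ s⁻¹)
    L ⇌ D (K = 1.20, k = 1.40 × 10⁻⁵ s⁻¹)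

At dusk D stands at 40.4 %, so c_D/c_L in that tank is 0.858, below the 2.17 I counted, and the scheme has a way back from D to L. What is neither L nor D at dusk is 12.5 %, against 12.6 % from the turnovers. Summer read at 30 h has had 3.45 turnovers, which leave 3.16 %, and Q with Z stand there at 3.07 %.

The earlier runs and the new flask come from a simulation with made-up constants; noise was put on by code.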